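The readings were generated by integration for an exercise; the scatter is artificial.

| flask | starting material | catalyst | time |
|---|---|---|---|
| autumn | 1.00 M | 0.0100 M |  |
| dawn | 0.500 M | 0.0100 M |  |
| summer | 1.50 M | 0.0100 M |  |
| midnight | 2.00 M | 0.0300 M | 12 min |

| run | time / min | [target] / M |
|---|---|---|
| autumn run | 1.7 | 0.108 |
| autumn run | 3.4 | 0.153 |
| autumn run | 5.1 | 0.244 |
| autumn run | 6.9 | 0.310 |
| autumn run | 8.6 | 0.382 |
| autumn run | 10 | 0.416 |
| autumn run | 12 | 0.477 |
| dawn run | 1.7 | 0.069 |
| dawn run | 3.4 | 0.103 |
| dawn run | 5.1 | 0.187 |
| dawn run | 6.9 | 0.231 |
| dawn run | 8.6 | 0.261 |
| dawn run | 10 | 0.282 |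
| dawn run | 12 | 0.321 |
| summer run | 1.7 | 0.084 |
| summer run | 3.4 | 0.193 |
| summer run | 5.1 | 0.281 |
| summer run | 6.9 | 0.390 |
| summer run | 8.6 | 0.442 |
| summer run | 10 | 0.514 |
| summer run | 12 | 0.583 |

(readings scatter by 0.01 M)

* the exponent of [starting material] in the starting rate at the charge of the autumn run (at the point where two percent of the starting material have become target) (one fixed amount of target, the same in the runs compared)
* the dawn run starts with 0.500 M less of starting material than the autumn run, and with no target. Compared where both hold the same amount of starting material, once fifteen percent of what the dawn run was charged with has turned into target, is the dawn run faster, slower or alike (within a tenth)?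
* target in the midnight run at 12 min, as a share of the starting material charged

- Overall: starting material -> target, with catalyst as catalyst.
- Constant volume, constant temperature.
- A reading of a species includes what of it is bound.
- An order is taken over about fifteen percent of the charge, up and down.

- Slowness is what I read first: after 12 min the summer run holds 0.583 M of target, from a charge of 1.50 M of starting material. So I watch that run in slow motion.
- In the first instants there is no target and the charge is whole. Up to 3.4 min, target rises at 0.0568 M min⁻¹.
- In the middle, up to 8.6 min, it rises at 0.0479 M min⁻¹.
- In the last stretch it rises at 0.0415 M min⁻¹, slower than at first. The charge less target still stands at 0.917 M.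
- The curve bends gently, so I replace it by its mean, 0.0486 M min⁻¹. That mean lies 14.4% below the first stretch and 17.1% above the last.
- Dividing a mean rate by the catalyst charged gives what I carry: the mean turnover τ, the target made per catalyst per minute, averaged over the run (a mean turnover frequency). For the summer run, τ = 4.86 min⁻¹, at a mean starting material (charge less half the target) of 1.21 M.
- The autumn run gives τ = 3.97 min⁻¹ at 0.762 M. Between these two means I reckon an order in starting material of 0.434.
- The midnight run has 3.00 times the catalyst of the summer run. The earlier runs never varied catalyst, so proportionality is my assumption. With the summer τ, midnight makes 1.75 M of target, or 87.4% of its charge.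
- Its mean starting material is then 1.13 M, less than the summer run's. That shifts τ by 3.04%, so I let the estimate stand.
- The forecast gives an order of 0.38, the dawn run faster, and 70% for midnight, “assuming first order in catalyst” and letting the rate fall off late in the run. Its share is lower than mine.
- The simulation gives an order of 0.45. The dawn run is faster, by a ratio of 1.3. Midnight reaches 60.2%.

    catalyst + starting material ⇌ catalyst-substrate complex, settled at all times (4.970 L mol⁻¹)
    catalyst-substrate complex ⇌ target + catalyst (19.44 min⁻¹, 3.564 L mol⁻¹ min⁻¹)
    2 catalyst ⇌ resting dimer, settled at all times (133.0 L mol⁻¹)
    2 starting material ⇌ idle substrate dimer, settled at all times (22.10 L mol⁻¹)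

- The midnight run's τ is 3.34 min⁻¹, below the summer run's 4.86 min⁻¹. Two catalyst joining to resting dimer hold the apparent order in catalyst at 0.73, against 1.0 without that joining. Carrying the summer τ over with that order gives 3.61 min⁻¹. The simulated midnight run without the joining reaches 83.8%, a mean turnover of 4.66 min⁻¹.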